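The butenolide is treated as a masked 2-methoxyfuran. Its C5–O1–C2 segment comes intact from a 5-methoxyoxazole, and its C3=C4(Br) edge comes from a bromo-ynone. One Diels–Alder/retro-Diels–Alder operation joins C2 to C3 and C4 to C5 through a temporary oxa-aza-bicycle and extrudes acetonitrile. The feature exploited is the oxygen on C1′ beside ring carbon C3. Raised to a ketone, it polarises the alkyne so that the acyl-bearing carbon meets the methoxy-bearing oxazole carbon. The precursors are 1-bromohex-1-yn-3-one and 5-methoxy-2,4-dimethyloxazole. CBS reduction then sets C1′, and two halogenation–elimination steps turn the C5 methyl group into the (Z)-iodomethylidene lactone.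

Key step: step 4

Remark: the SMILES is read as (R) at C1′ and (Z) at the exocyclic alkene (iodine on the side of ring oxygen O1, away from C4). Lactone numbering is O1, C2 (C=O), C3 (side chain), C4 (Br), C5 (ylidene carbon).

Step 1
Reactants: 1 hex-1-yn-3-ol (racemic)
Product: 2 rac-1-bromohex-1-yn-3-ol
Conditions: NBS (1.1 equiv), AgNO3 (0.1 equiv), acetone, rt, dark
Reagents that add atoms: N-bromosuccinimide, O=C1CCC(=O)N1Br
Why: Silver-catalysed electrophilic bromination of a terminal alkyne via the silver acetylide is a standard route to 1-bromoalkynes and leaves the free propargylic alcohol untouched.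

Step 2
Reactants: 2 rac-1-bromohex-1-yn-3-ol
Product: 3 bromo-ynone 1-bromohex-1-yn-3-one
Conditions: Dess–Martin periodinane (1.2 equiv), CH2Cl2, 0 °C to rt; used without storage
Reagents that add atoms: none
Why: Dess–Martin oxidation converts the secondary propargylic alcohol into the ynone under neutral, non-nucleophilic conditions that spare the electrophilic C(sp)–Br bond, and it erases the racemic centre, which is set anew in step 5.

Step 3
Reactants: 4 methyl N-acetyl-L-alaninate
Product: 5 oxazole 5-methoxy-2,4-dimethyl-1,3-oxazole
Conditions: P2O5, CHCl3, reflux; cold aqueous base work-up, distillation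
Reagents that add atoms: none
Why: Robinson–Gabriel-type cyclodehydration of an N-acyl amino ester closes the amide oxygen onto the activated ester carbonyl to give the 5-alkoxyoxazole, and the alanine stereocentre is lost on aromatisation.

Step 4
Reactants: 3 bromo-ynone 1-bromohex-1-yn-3-one; 5 oxazole 5-methoxy-2,4-dimethyl-1,3-oxazole
Product: 7 furyl ketone 1-(4-bromo-2-methoxy-5-methylfuran-3-yl)butan-1-one, via oxa-aza-norbornadiene cycloadduct 6 (not isolated)
Conditions: 3 (1.0 equiv), 5 (1.5 equiv), toluene, 80 °C, N2, dark
Reagents that add atoms: none
Why: The 2-azadiene of 5 (oxazole C2=N3–C4=C5, raised in energy by the 5-methoxy group) adds in a concerted normal-electron-demand [4+2] cycloaddition across the electron-poor triple bond of 3 to give the 7-oxa-2-azanorbornadiene 6, which at the same temperature loses acetonitrile by retro-[4+2] to leave the aromatic furan 7. The closest known reaction type is the oxazole–alkyne Diels–Alder/retro-Diels–Alder furan synthesis, established for 5-alkoxyoxazoles with acetylenic esters and ketones, while 3-bromopropiolates are proven dienophiles towards furans and pyrroles. The closure is an intermolecular suprafacial [4πs+2πs] cycloaddition that closes the six-membered aza ring and the five-membered oxa-bridged ring of 6 together, and the cycloreversion keeps only the five-membered ring that becomes O1–C2–C3–C4–C5 of the lactone. The two bridgehead stereocentres of 6 form as a racemate and vanish with the nitrile, so no stereocontrol is needed here. The selectivity needed is regiochemical: the largest HOMO coefficient of the methoxy-terminated diene lies at oxazole C2 and the largest LUMO coefficient of the ynone at its bromine-bearing β-carbon, so the acyl-bearing carbon should bond to the methoxy-bearing oxazole C5, the same orientation that 2-methylfuran shows towards methyl 3-bromopropiolate. A non-polar solvent, a moderate temperature and an excess of 5 should hold back conjugate addition of the oxazole nitrogen to 3 and a second cycloaddition of the deactivated, fully substituted furan 7.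

Step 5
Reactants: 7 furyl ketone 1-(4-bromo-2-methoxy-5-methylfuran-3-yl)butan-1-one
Product: 8 (1R)-1-(4-bromo-2-methoxy-5-methylfuran-3-yl)butan-1-ol
Conditions: (S)-2-methyl-CBS-oxazaborolidine (0.2 equiv), BH3·SMe2 (0.7 equiv), THF, −20 °C; MeOH quench, pH 7 buffer
Reagents that add atoms: none
Why: In this Corey–Bakshi–Shibata reduction the (S)-oxazaborolidine binds the ketone anti to the larger furyl group and delivers hydride to the face that gives the (R)-carbinol, as it does with acetophenone, while low temperature and a buffered work-up should keep the ionisable furylic C–O bond intact.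

Step 6
Reactants: 8 (1R)-1-(4-bromo-2-methoxy-5-methylfuran-3-yl)butan-1-ol
Product: 9 (1R)-1-(4-bromo-2-methoxy-5-methylfuran-3-yl)butyl acetate
Conditions: Ac2O (1.5 equiv), Et3N (2 equiv), DMAP (0.05 equiv), CH2Cl2, 0 °C
Reagents that add atoms: acetic anhydride, CC(=O)OC(C)=O
Why: DMAP-catalysed O-acylation under basic conditions does not touch the C–O bond of the stereocentre, so the (R) configuration is retained.

Step 7
Reactants: 9 (1R)-1-(4-bromo-2-methoxy-5-methylfuran-3-yl)butyl acetate
Product: 11 (1R)-1-(4-bromo-5-methylidene-2-oxo-2,5-dihydrofuran-3-yl)butyl acetate, via dibromolactone 10 (not isolated)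
Conditions: Br2 (1.0 equiv), CH2Cl2, −78 to −20 °C; then Et3N (2.5 equiv), −20 to 0 °C
Reagents that add atoms: bromine, BrBr (its atom is held only in 10 and leaves again as bromide; 11 keeps none of it)
Why: Electrophilic halogenation of the 2-alkoxyfuran at C5 (ipso to methyl) gives an O-methyl lactonium ion that bromide demethylates to the 5-bromobutenolide 10, and amine-induced dehydrobromination towards the methyl group then gives the 5-methylidene butenolide, the same halogenation–dehydrohalogenation logic that converts α-angelica lactone into protoanemonin.

Step 8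
Reactants: 11 (1R)-1-(4-bromo-5-methylidene-2-oxo-2,5-dihydrofuran-3-yl)butyl acetate
Product: 13 (1R)-1-[(5Z)-4-bromo-5-(iodomethylidene)-2-oxo-2,5-dihydrofuran-3-yl]butyl acetate, via iodochloride adduct 12 (not isolated)
Conditions: ICl (1.05 equiv), CH2Cl2, −78 to −20 °C, dark; then iPr2NEt (2 equiv), −20 °C to rt
Reagents that add atoms: iodine monochloride, ClI
Why: Polar addition of I–Cl to the enol-ester alkene (iodine to the terminal CH2, chloride to the oxygen-stabilised C5) followed by E2 loss of HCl is the iodine counterpart of the bromination–dehydrobromination used on 5-methylidene butenolides, and the (Z)-alkene should result because iodine avoids the C4 bromine both in the elimination conformer and in the product.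

Compound list
1 | hex-1-yn-3-ol (racemic) | CCCC(O)C#C | starting material
2 | rac-1-bromohex-1-yn-3-ol | CCCC(O)C#CBr | intermediate
3 | 1-bromohex-1-yn-3-one | CCCC(=O)C#CBr | intermediate
4 | methyl N-acetyl-L-alaninate (methyl (2S)-2-acetamidopropanoate) | C[C@H](NC(C)=O)C(=O)OC | starting material
5 | 5-methoxy-2,4-dimethyl-1,3-oxazole | COc1oc(C)nc1C | intermediate
6 | 1-(6-bromo-4-methoxy-1,3-dimethyl-7-oxa-2-azabicyclo[2.2.1]hepta-2,5-dien-5-yl)butan-1-one (racemic, transient) | CCCC(=O)C1=C(Br)C2(C)N=C(C)C1(OC)O2 | intermediate
7 | 1-(4-bromo-2-methoxy-5-methylfuran-3-yl)butan-1-one | CCCC(=O)c1c(Br)c(C)oc1OC | intermediate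
8 | (1R)-1-(4-bromo-2-methoxy-5-methylfuran-3-yl)butan-1-ol | CCC[C@@H](O)c1c(Br)c(C)oc1OC | intermediate
9 | (1R)-1-(4-bromo-2-methoxy-5-methylfuran-3-yl)butyl acetate | CCC[C@@H](OC(C)=O)c1c(Br)c(C)oc1OC | intermediate
10 | (1R)-1-(4,5-dibromo-5-methyl-2-oxo-2,5-dihydrofuran-3-yl)butyl acetate (C5 epimers, transient) | CCC[C@@H](OC(C)=O)C1=C(Br)C(C)(Br)OC1=O | intermediate
11 | (1R)-1-(4-bromo-5-methylidene-2-oxo-2,5-dihydrofuran-3-yl)butyl acetate | CCC[C@@H](OC(C)=O)C1=C(Br)C(=C)OC1=O | intermediate
12 | (1R)-1-[4-bromo-5-chloro-5-(iodomethyl)-2-oxo-2,5-dihydrofuran-3-yl]butyl acetate (C5 epimers, transient) | CCC[C@@H](OC(C)=O)C1=C(Br)C(Cl)(CI)OC1=O | intermediate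
13 | (1R)-1-[(5Z)-4-bromo-5-(iodomethylidene)-2-oxo-2,5-dihydrofuran-3-yl]butyl acetate | CCC[C@@H](OC(C)=O)C1=C(Br)/C(=C/I)OC1=O | target

Total step count: 8. Longest linear sequence: 7 (steps 1, 2, 4, 5, 6, 7, 8).

Steps most likely to fail

Step 4. The bromo-ynone may be consumed by conjugate addition–elimination of the oxazole nitrogen at its bromine-bearing carbon. It may also decompose thermally or add with eroded regiocontrol. The fallback takes the halogen out of the cycloaddition and puts it on the furan afterwards. It sets out from 1 and 5. Dess–Martin oxidation of 1 gives hex-1-yn-3-one F1. Its terminal, less hindered and more strongly polarised triple bond adds to 5 (toluene, 60 °C) through the oxa-aza-norbornadiene cycloadduct F2. F2 loses acetonitrile to give 1-(2-methoxy-5-methylfuran-3-yl)butan-1-one F3. Electrophilic bromination of the only free ring position C4 (NBS, MeCN, 0 °C, dark) comes back to the route at 7.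

Step 5. Three things may go wrong:
- Facial discrimination may be poor, because the twisted, doubly ortho-substituted furyl group is set against an n-propyl chain.
- The donor-conjugated ketone may react sluggishly.
- The boron alkoxide may ionise at the furylic carbon, causing racemisation or over-reduction.

The fallback replaces reagent control by resolution. It sets out from 7. NaBH4 in MeOH at 0 °C (basic, not Lewis acidic) gives racemic 1-(4-bromo-2-methoxy-5-methylfuran-3-yl)butan-1-ol F4. Burkholderia cepacia lipase with vinyl acetate in MTBE at 30 °C should acylate the (R)-enantiomer, following the empirical size rule for secondary alcohols. This comes back to the route directly at 9. The unreacted (1S)-1-(4-bromo-2-methoxy-5-methylfuran-3-yl)butan-1-ol F5 is removed on base-washed silica.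

Step 8. The vicinal iodochloride may revert to the alkene by base- or halide-induced loss of I–Cl instead of HCl. The elimination may also give mixed alkene geometry. The fallback passes through an isolable hemiketal and removes water under thermodynamic control. It sets out from 11. NIS in MeCN/H2O at 0 °C gives (1R)-1-[4-bromo-5-hydroxy-5-(iodomethyl)-2-oxo-2,5-dihydrofuran-3-yl]butyl acetate F6. Dehydration with P2O5 in refluxing CH2Cl2, as practised on the bromomethyl analogues, comes back to the route at 13, where the (Z)-isomer is the less strained one.

Further compounds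
F1 | step 4 | hex-1-yn-3-one | CCCC(=O)C#C
F2 | step 4 | 1-(4-methoxy-1,3-dimethyl-7-oxa-2-azabicyclo[2.2.1]hepta-2,5-dien-5-yl)butan-1-one (racemic, transient) | CCCC(=O)C1=CC2(C)N=C(C)C1(OC)O2
F3 | step 4 | 1-(2-methoxy-5-methylfuran-3-yl)butan-1-one | CCCC(=O)c1cc(C)oc1OC
F4 | step 5 | rac-1-(4-bromo-2-methoxy-5-methylfuran-3-yl)butan-1-ol | CCCC(O)c1c(Br)c(C)oc1OC
F5 | step 5 | (1S)-1-(4-bromo-2-methoxy-5-methylfuran-3-yl)butan-1-ol | CCC[C@H](O)c1c(Br)c(C)oc1OC
F6 | step 8 | (1R)-1-[4-bromo-5-hydroxy-5-(iodomethyl)-2-oxo-2,5-dihydrofuran-3-yl]butyl acetate (C5 epimers) | CCC[C@@H](OC(C)=O)C1=C(Br)C(O)(CI)OC1=O
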